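Readings and results come from a simulation on assumed constants; scatter was added.

How much target stands in the grey flask at 30 h, and does any remedy add to it?

| flask | substrate | reagent | transfer agent | initiator | temperature | remark | time |
|---|---|---|---|---|---|---|---|
| grey | 0.40 M | 0.44 M | 0.040 M | 18 mM | −20 °C | the very flask that is asked about, followed so far |  |
| violet | 0.40 M | 0.66 M | 0.040 M | 18 mM | −20 °C | run made earlier |  |
| flask | 0.40 M | 0.440 M | 0.0400 M | 18 mM | −20 °C |  | 30 h |

| run | time / h | target / % | substrate / % |
|---|---|---|---|
| grey | 2.50 | 23.8 | 61.9 |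
| grey | 6.00 | 46.0 | 27.9 |
| grey | 12.0 | 69.4 | 1.7 |
| grey | 20.0 | 72.9 | 0.4 |
| violet | 0.417 | 6.0 | 89.0 |
| violet | 1.00 | 13.8 | 78.3 |
| violet | 2.00 | 27.4 | 61.4 |
| violet | 3.00 | 38.9 | 43.2 |

(scatter of a reading: 1 percentage point)

- noon: change nothing and wait 2.5 d more
- spring: at 30 h take out 90 % of the by-product then present, then wait 2.5 d
- dawn: at 30 h add reagent, 100 % of the amount charged, then wait 2.5 d
- winter: at 30 h raise the temperature by 10 K, then wait 2.5 d

- target, in percent of the substrate first charged, at 30 h
- the remedy with the largest gain of target, or "none" below 2 percentage points (noon / spring / dawn / winter / none)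
- target present, in percent of the substrate first charged, after dawn
- target present, in percent of the substrate first charged, after winter

- additions leave the volume as it is
- the numbers in the tables scatter with a standard deviation of 1 percentage point
- the earlier runs do not show what temperature does; that part of a forecast is a guess

My first estimate is a plateau: the grey substrate reads 0.4 % at 20.0 h, so the target should stay near 72.9 %. But target and substrate then leave 26.7 % of the charge unread. I call this the gap, the mass-balance deficit: charged substrate that is now neither target nor substrate.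

Is the gap a loss tied to the reagent? At 2.50 h the grey gap is 14.3 %. The violet run, with 1.50 times the reagent, brackets it with 11.2 % at 2.00 h and 17.9 % at 3.00 h. So the gap does not follow the reagent.

Is it dead, then, or a store? A store would shrink. Between 12.0 h and 20.0 h the grey gap falls from 28.9 % to 26.7 %. The objection is strong: this fall of 2.2 percentage points barely exceeds the 2 points scatter of such a difference. I take it as a weak sign.

As a straight line, that fall returns 19 points by 90.0 h. But the pace should shrink with the store, so I put that answer back and let the gap decay in proportion to itself, at 0.00990 h⁻¹. Counting its fall as target, the grey flask holds 75.8 % at 30 h. Waiting leaves a gap of 13.4 %, a gain of 11 points, which is more than the 2 points mark. Since the gap ignored the reagent, I expect dawn to give about the same, 86.6 %. Warmth might empty the store faster, but that is a guess, so I choose winter.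

The forecast differs. It gives 73 % (range 71 % to 75.5 %), best remedy none, 73.5 % after dawn and 72.5 % after winter: “The lost material therefore looks like an irreversible side channel, not a reagent shortage.”

The flask gives 74.6 %, 84.6 % after dawn and 94.4 % after winter, the best remedy being winter.

    initiator → 2 initiating radical (k = 5.24 × 10⁻⁶ s⁻¹, Ea = 83.0 kJ mol⁻¹)
    substrate + initiating radical → capped initiator + first chain carrier (k = 1.67 × 10⁵ M⁻¹ s⁻¹, Ea = 10.0 kJ mol⁻¹)
    reagent + first chain carrier → target + second chain carrier (k = 5770 M⁻¹ s⁻¹, Ea = 20.0 kJ mol⁻¹)
    substrate + second chain carrier → by-product + first chain carrier (k = 1760 M⁻¹ s⁻¹, Ea = 35.0 kJ mol⁻¹)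
    transfer agent + first chain carrier → side product + idle radical (kL = 856 M⁻¹ s⁻¹, Ea = 39.0 kJ mol⁻¹)
    2 idle radical → ended radicals (k = 3.60 × 10⁶ M⁻¹ s⁻¹, Ea = 11.0 kJ mol⁻¹)
    2 second chain carrier → ended chains A (k = 1.50 × 10⁶ M⁻¹ s⁻¹, Ea = 20.0 kJ mol⁻¹)
    2 first chain carrier → ended chains B (k = 8.00 × 10⁸ M⁻¹ s⁻¹, Ea = 8.00 kJ mol⁻¹)
    substrate ⇌ dormant form (K = 7.30, k = 2.00 × 10⁻⁵ s⁻¹, Ea = 76.0 kJ mol⁻¹, ΔH = −21.0 kJ mol⁻¹)
    (constants at −20 °C)

At 4.48 h the chain step uses substrate 2.2 times as fast as the forward step to the dormant form; at 30.0 h that ratio is 16. The gap read 26.7 % at 20.0 h. The same subtraction on the flask at 30.0 h gives 25.3 %, with the dormant form at 23.4 % and the side product at 1.55 %, and winter's gain equals 78.3 % of that gap. In the neighbour charged with 0.16 M of transfer agent, the same subtraction gives a gap of 49.0 %. That flask computes to 45.5 % dormant form and 3.50 % side product.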